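Do not read "held" as "free". G is held, yet each D must still cross into the liquid, and that crossing has a ceiling.

J 0.049 M; G 2.8 mM (held); Z 33 µM (in portions, 4); time 25 h; the portions of Z follow each other after 2.5 min, the first at the start

    G ⇌ D, rate k1*(csat - [D]) (k1 = 0.377 min⁻¹, csat = 2.8 mM)
    J + D + Z → Z + X (k2 = 14900 L² mol⁻² s⁻¹)
    D + X → D.X (k3 = 9.68 L mol⁻¹ min⁻¹)

- at the start none of D is dissolved
- the reaction counts as stopped when no species that holds the J changes by six tenths of a point or more over the second half of the time
- run time (flask): 25 h

- why nothing more happens at 25 h, or that something still does (it is still moving / no working catalyst is left / all of J has reacted)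
- share of the J used up at 25 h
- D.X at 25 h, in percent of the J charged

Turn the question round: what must be true for J or X to be left? Follow one J. It meets no fork: it takes a D at Z and becomes X, and X takes a second D and becomes D.X. So the flask needs 0.0980 M of D. At c(D) zero the crossing carries 1.06 mM min⁻¹, and c(D) cannot go lower. The quotient is 92.8 min: the delivery time, the shortest span in which G can supply two D for each J charged.

At saturation and with the whole charge of Z, J has a pseudo-first-order lifetime of 12.1 min. X has one of 36.9 min at saturation, and the delivery time is longer than both. Add the links in series: 2.36 h. On this estimate, J or X remains if the run is short against this sum. It is not: 25 h is 10.6 such sums. Taking the sum as one decay time, my reckoning gives all of J has reacted, J used up >99.9%, and D.X >99.9%.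

The forecast says all of J has reacted, J used up 100%, D.X 100%. Its grounds: “gas transfer of about 1 mM/min can supply the roughly 0.098 M of D needed”.

The flask gives all of J has reacted, J used up 100%, D.X 100%.

In this flask, the passage of G into D reaches half of its turnover at 1.13 h. Half the delivery time is 0.773 h, and the reading lies later. After 2.50 h, which is 1.62 delivery times, 87% of that turnover stands done. The neighbouring flask differs in its time of reading, 15 h. That is 9.70 delivery times and 6.36 sums, which on my estimate gives D.X 99.8%. The neighbouring flask reads D.X 100%, with 0% of its J left.

All constants are invented; no experiment stands behind them.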